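**Retrosynthetic overview**
1. Forward map: 1 + 2 → 3; 3 + 4 → 5; 5 + 4 → 6; 6 + 4 → 7.
2. Disconnection A (last step): one of the two C–prenyl bonds at the quaternary C4 of 7 is cut back to the aromatic diprenyl ketone 6 and prenyl bromide 4 (alkylative dearomatisation).
3. Disconnection B: the two aryl–prenyl bonds of 6 are cut one at a time, back to 5 and then to 3 (phenoxide C-alkylation, one prenyl group per step).
4. Disconnection C: the aryl–C(=O) bond of 3 is cut back to phloroglucinol 1 and benzoyl chloride 2 (Friedel–Crafts acylation).
5. Rings and stereochemistry: no ring is built (the carbocycle is the ring of 1, dearomatised in the last step; the phenyl ring arrives with 2), and there is no stereocentre to set.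

**Assumptions**
- The target has no stereocentre (C4 carries two identical prenyl groups) and no stereogenic double bond, so it is achiral and no asymmetric step is needed. The enol tautomer drawn in the SMILES interconverts freely with the other enol forms.
- Only bulk commodity chemicals are counted as starting materials, so ketone 3 is made. It is also a catalogue compound, and buying it would shorten the route by one step.
- Each prenyl group is introduced in its own step with about one equivalent of 4, and 5 and 6 are isolated, so the degree of alkylation is set by stoichiometry.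

**Route**

Step 1
Reactants: 1 phloroglucinol (benzene-1,3,5-triol, anhydrous); 2 benzoyl chloride (1.05 equiv)
Product: 3 phenyl(2,4,6-trihydroxyphenyl)methanone (2,4,6-trihydroxybenzophenone)
Conditions: AlCl3 (3.5 equiv), PhNO2, 65 °C, 3 h; then ice/aq. HCl (AlCl3 leaves unchanged in the acidic aqueous layer)
Reagents that add atoms: none
Why: Friedel–Crafts acylation, in which the acylium–AlCl3 complex of 2 attacks the very electron-rich ring of 1 (its three free positions are equivalent, so there is no regiochemical question) and the aluminium-chelated ortho-hydroxy ketone formed is deactivated toward a second acylation; no stereocentre is formed.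

Step 2
Reactants: 3 phenyl(2,4,6-trihydroxyphenyl)methanone; 4 prenyl bromide (1-bromo-3-methylbut-2-ene, 1.0 equiv)
Product: 5 phenyl[2,4,6-trihydroxy-3-(3-methylbut-2-en-1-yl)phenyl]methanone (monoprenyl ketone)
Conditions: 10% aq. KOH (1.1 equiv), 0 °C, 4 added dropwise, 2 h; aq. HCl to pH 2, EtOAc extraction; chromatography (unreacted 3 recovered)
Reagents that add atoms: none
Why: SN2 C-alkylation of an ambident phenoxide (nuclear prenylation), in which the hydrogen-bonded phenoxide oxygens in water leave a ring carbon to attack the soft allylic bromide, the two free CH positions of 3 are equivalent so only one monoprenyl isomer can form, and one equivalent of 4 holds the reaction at 5; no stereocentre is formed.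

Step 3
Reactants: 5 phenyl[2,4,6-trihydroxy-3-(3-methylbut-2-en-1-yl)phenyl]methanone; 4 prenyl bromide (1.1 equiv)
Product: 6 phenyl[2,4,6-trihydroxy-3,5-bis(3-methylbut-2-en-1-yl)phenyl]methanone (diprenyl ketone)
Conditions: 10% aq. KOH (1.1 equiv), 0 °C, 4 added dropwise, 2 h; aq. HCl to pH 2, EtOAc extraction; chromatography
Reagents that add atoms: none
Why: Second SN2 C-prenylation of the phenoxide, in which the one remaining unsubstituted ring carbon of 5 is the least hindered nucleophilic site and its alkylation is followed by re-aromatisation, so it is favoured over attack at the prenyl- or benzoyl-bearing carbons and gives the symmetrical ketone 6; no stereocentre is formed.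

Step 4
Reactants: 6 phenyl[2,4,6-trihydroxy-3,5-bis(3-methylbut-2-en-1-yl)phenyl]methanone; 4 prenyl bromide (1.1 equiv)
Product: 7 2-benzoyl-3,5-dihydroxy-4,4,6-tris(3-methylbut-2-en-1-yl)cyclohexa-2,5-dien-1-one (target)
Conditions: NaOMe (1.1 equiv), degassed MeOH, Ar, 0 °C, 4 added dropwise over 1 h; 0 °C → rt, 12 h; dilute aq. HCl/Et2O extraction; chromatography or crystallisation from hexane
Reagents that add atoms: none
Why: Alkylative dearomatisation by SN2 C-prenylation, as in the synthesis of the hop β-acids, in which the phenoxide of 6 (no ring CH left) is alkylated at one of its two equivalent prenylated carbons and not at the deactivated, hindered benzoyl-bearing carbon, giving the stable enolised β-triketone 7, whose new quaternary carbon bears two identical prenyl groups and so is not a stereocentre.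

**Compound list**
1 | phloroglucinol (benzene-1,3,5-triol) | Oc1cc(O)cc(O)c1 | starting material
2 | benzoyl chloride | O=C(Cl)c1ccccc1 | starting material
3 | phenyl(2,4,6-trihydroxyphenyl)methanone (2,4,6-trihydroxybenzophenone) | O=C(c1ccccc1)c1c(O)cc(O)cc1O | intermediate
4 | prenyl bromide (1-bromo-3-methylbut-2-ene) | CC(C)=CCBr | starting material
5 | phenyl[2,4,6-trihydroxy-3-(3-methylbut-2-en-1-yl)phenyl]methanone (monoprenyl ketone) | CC(C)=CCc1c(O)cc(O)c(C(=O)c2ccccc2)c1O | intermediate
6 | phenyl[2,4,6-trihydroxy-3,5-bis(3-methylbut-2-en-1-yl)phenyl]methanone (diprenyl ketone) | CC(C)=CCc1c(O)c(CC=C(C)C)c(O)c(C(=O)c2ccccc2)c1O | intermediate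
7 | 2-benzoyl-3,5-dihydroxy-4,4,6-tris(3-methylbut-2-en-1-yl)cyclohexa-2,5-dien-1-one (CNP0210463.0; achiral) | CC(C)=CCC1=C(O)C(CC=C(C)C)(CC=C(C)C)C(O)=C(C(=O)c2ccccc2)C1=O | target

**Step count and risk**

Total steps: 4. Longest linear sequence: 4 (1 → 3 → 5 → 6 → 7).

Most likely to fail: step 4. The phenoxide of 6 can be alkylated on oxygen or at the benzoyl-bearing carbon, and product 7 can take up a fourth prenyl group, so the yield may be low and the separation hard. The fallback sets out from 6 and comes back at 7. Ketone 6 is treated with allyl methyl carbonate (1.1 equiv) and the zerovalent palladium complex Pd(PPh3)4 (3 mol %) in THF at rt. This is a Tsuji–Trost allylation: the π-allyl electrophile is soft and any O-allyl ether re-ionises under the catalyst, so the allyl group ends on carbon. It gives the racemic allyl dienone 2-benzoyl-3,5-dihydroxy-4,6-bis(3-methylbut-2-en-1-yl)-4-(prop-2-en-1-yl)cyclohexa-2,5-dien-1-one F1. An olefin cross-metathesis of F1 with excess 2-methylbut-2-ene then turns the allyl group into a prenyl group and gives 7. It uses the second-generation Grubbs catalyst (H2IMes)(PCy3)Cl2Ru=CHPh (5 mol %) in CH2Cl2 at 40 °C. The prenyl groups already present only exchange degenerately, and the stereocentre of F1 disappears.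

Second most likely to fail: step 2. Direct monoprenylation can give mixtures of 3, 5, 6 and O-prenyl ethers. The fallback sets out from 3 and comes back at 5. It places the carbon substituent by an O-allylation and Claisen rearrangement, which can only deliver one group.
- Ketone 3 is O-allylated at the non-chelated 4-hydroxyl with allyl bromide (1.0 equiv) and K2CO3 (1.0 equiv) in acetone at reflux. This gives the allyl ether [2,6-dihydroxy-4-(prop-2-en-1-yloxy)phenyl](phenyl)methanone F2.
- Heating F2 in N,N-diethylaniline at 190 °C brings about an aromatic Claisen rearrangement to either of the two equivalent ortho positions. This gives the C-allyl ketone phenyl[2,4,6-trihydroxy-3-(prop-2-en-1-yl)phenyl]methanone F3.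
- Cross-metathesis of F3 with excess 2-methylbut-2-ene and the second-generation Grubbs catalyst (H2IMes)(PCy3)Cl2Ru=CHPh (5 mol %) in CH2Cl2 at 40 °C gives 5.

Third most likely to fail: step 3. The second prenyl group can go onto the already prenylated carbon or onto oxygen instead of the free ring CH. The fallback sets out from 5 and comes back at 6. It uses the Claisen rearrangement of a 1,1-dimethylallyl ether, which delivers a linear prenyl group to the only free ortho position.
- Ketone 5 is etherified at the 4-hydroxyl with 3-chloro-3-methylbut-1-yne (1.2 equiv), K2CO3 (1.2 equiv) and KI (10 mol %) in acetone at 50 °C. This gives the propargyl ether {2,6-dihydroxy-3-(3-methylbut-2-en-1-yl)-4-[(2-methylbut-3-yn-2-yl)oxy]phenyl}(phenyl)methanone F4.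
- Semi-hydrogenation of F4 with H2 (1 atm) over Lindlar catalyst (Pd on CaCO3 poisoned with Pb(OAc)2) and quinoline in EtOAc at rt reduces only the terminal alkyne. This gives the allyl ether {2,6-dihydroxy-3-(3-methylbut-2-en-1-yl)-4-[(2-methylbut-3-en-2-yl)oxy]phenyl}(phenyl)methanone F5.
- Heating F5 in xylene at 130 °C brings about the [3,3] shift to C5 with allyl inversion, and tautomerisation gives 6.

**Further compounds**
F1 | step 4 | 2-benzoyl-3,5-dihydroxy-4,6-bis(3-methylbut-2-en-1-yl)-4-(prop-2-en-1-yl)cyclohexa-2,5-dien-1-one (racemic) | C=CCC1(CC=C(C)C)C(O)=C(CC=C(C)C)C(=O)C(C(=O)c2ccccc2)=C1O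
F2 | step 2 | [2,6-dihydroxy-4-(prop-2-en-1-yloxy)phenyl](phenyl)methanone | C=CCOc1cc(O)c(C(=O)c2ccccc2)c(O)c1
F3 | step 2 | phenyl[2,4,6-trihydroxy-3-(prop-2-en-1-yl)phenyl]methanone | C=CCc1c(O)cc(O)c(C(=O)c2ccccc2)c1O
F4 | step 3 | {2,6-dihydroxy-3-(3-methylbut-2-en-1-yl)-4-[(2-methylbut-3-yn-2-yl)oxy]phenyl}(phenyl)methanone | C#CC(C)(C)Oc1cc(O)c(C(=O)c2ccccc2)c(O)c1CC=C(C)C
F5 | step 3 | {2,6-dihydroxy-3-(3-methylbut-2-en-1-yl)-4-[(2-methylbut-3-en-2-yl)oxy]phenyl}(phenyl)methanone | C=CC(C)(C)Oc1cc(O)c(C(=O)c2ccccc2)c(O)c1CC=C(C)C
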